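Ring carbons are numbered C1 (C–OAc), C2 (CH2), C3 (C–Br), C4 (CMe2), C5 (C–Cl), C6 (ring alkene carbon); the side chain is C7 (=CH) and C8 (CH2Br). The retrosynthesis turns C8–Br, C5–Cl, C3–Br and the C1 acetate back into C–O groups (C3 and C5 with inversion), then cuts ring bond C2–C3 (aldol), then C6–C1 (Stille coupling) and C6–C7 (Claisen-type condensation) of a butenolide built on (R)-pantolactone.
Enabling feature: C2 is the only methylene between C1 and C3, and C3 sits on quaternary C4, so a C3 aldehyde has no α-hydrogen while a C1 methyl ketone can enolise only towards C2; joining C2 to C3 makes the single carbocycle (ring A).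
Forward: C3–C6 come from (R)-pantolactone; its O-acetate is cyclised to a tetronic acid (adds C7, C8), the enol triflate is coupled with a 1-ethoxyvinyl stannane (adds C1, C2), and reduction opens the butenolide to a diol with C8 and C5 cis on C6=C7; silylation, unmasking and oxidation give the keto aldehyde.
Ring A is then closed by a silyl-triflate-mediated Mukaiyama aldol, followed by C1 reduction and acetylation, bromide at C3, chloride at C5 and bromide at C8.
Stereochemistry: C5 comes from the chiral pool and is inverted by chloride at the end; C3 is set in the aldol trans to the C5 silyl ether and inverted by bromide; C1 is set by hydride attack anti to the axial C5 silyloxy group; the alkene geometry is fixed by the butenolide ring.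
Key step: step 9

Step 1
Reactants: 1 (R)-pantolactone, (3R)-3-hydroxy-4,4-dimethyloxolan-2-one; 2 acetic anhydride
Product: 3 (3R)-4,4-dimethyl-2-oxooxolan-3-yl acetate
Conditions: Ac2O, pyridine, DMAP (cat.), CH2Cl2, 0 °C to rt
Reagents that add atoms: acetic anhydride (2), CC(=O)OC(C)=O
Why: DMAP-catalysed esterification of the secondary hydroxyl attaches the two carbons that become C7 and C8 and leaves the C5 stereocentre untouched.

Step 2
Reactants: 3 O-acetyl-(R)-pantolactone
Product: 6 (5R)-4-hydroxy-5-{2-methyl-1-[(triethylsilyl)oxy]propan-2-yl}furan-2(5H)-one, via dilithium tetronate alkoxide 4 (not isolated), via bis(triethylsilyl) derivative 5 (not isolated)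
Conditions: LiN(SiMe3)2 (2.2 equiv), THF, −78 to 0 °C; Et3SiCl (2.5 equiv), −78 to 0 °C; aq. NaH2PO4 work-up
Reagents that add atoms: chlorotriethylsilane, CC[Si](Cl)(CC)CC
Why: Lacey–Dieckmann condensation (intramolecular Claisen): the lithium enolate of the acetate adds 5-exo-trig to the lactone carbonyl C6, the tetrahedral intermediate collapses by opening the pantolactone ring to the tetronate, the freed C3 alkoxide is capped by Et3SiCl and the silyl tetronate is hydrolysed on work-up, while the hindered C5–H next to quaternary C4 is not removed by the bulky amide, so C5 keeps its configuration.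

Step 3
Reactants: 6 tetronic acid silyl ether
Product: 7 (2R)-2-{2-methyl-1-[(triethylsilyl)oxy]propan-2-yl}-5-oxo-2,5-dihydrofuran-3-yl trifluoromethanesulfonate
Conditions: Tf2O, i-Pr2NEt, CH2Cl2, −78 °C
Reagents that add atoms: trifluoromethanesulfonic anhydride, O=S(=O)(OS(=O)(=O)C(F)(F)F)C(F)(F)F
Why: O-sulfonylation of the acidic tetronic enol (enol triflate formation) activates C6 for coupling, and the low temperature and hindered amine leave the γ-hydrogen at C5 in place.

Step 4
Reactants: 7 butenolide triflate; 8 tributyl(1-ethoxyethenyl)stannane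
Product: 9 (5R)-4-(1-ethoxyethenyl)-5-{2-methyl-1-[(triethylsilyl)oxy]propan-2-yl}furan-2(5H)-one
Conditions: Pd(PPh3)4 (5 mol %), LiCl, THF, 60 °C
Reagents that add atoms: tributyl(1-ethoxyethenyl)stannane (8), CCCC[Sn](CCCC)(CCCC)C(=C)OCC
Why: Stille cross-coupling of the vinyl triflate forms C6–C1 and brings in C1 and C2 as an enol ether (masked acetyl group) under neutral conditions that do not epimerise C5.

Step 5
Reactants: 9 ethoxyvinyl butenolide
Product: 10 (2E,4R)-3-(1-ethoxyethenyl)-5,5-dimethyl-6-[(triethylsilyl)oxy]hex-2-ene-1,4-diol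
Conditions: i-Bu2AlH (4 equiv), CH2Cl2, −78 to 0 °C; aq. potassium sodium tartrate
Reagents that add atoms: none
Why: Exhaustive hydride reduction of the butenolide (lactone to lactol to diol) opens the ring to an ene-1,4-diol in which C8 and C5 must be cis on C6=C7 because both were members of the five-membered ring, and the enol ether and silyl ether are inert to the hydride.

Step 6
Reactants: 10 ene-diol
Product: 12 (2E,4R)-1-[(tert-butyldiphenylsilyl)oxy]-3-(1-ethoxyethenyl)-5,5-dimethyl-4,6-bis[(triethylsilyl)oxy]hex-2-ene, via C8 tert-butyldiphenylsilyl ether 11 (not isolated)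
Conditions: t-BuPh2SiCl (1.05 equiv), imidazole, CH2Cl2, 0 °C; then 2,6-lutidine, Et3SiOTf, −78 to 0 °C
Reagents that add atoms: tert-butylchlorodiphenylsilane, CC(C)(C)[Si](Cl)(c1ccccc1)c1ccccc1; triethylsilyl trifluoromethanesulfonate, CC[Si](CC)(CC)OS(=O)(=O)C(F)(F)F
Why: Sequential silyl ether formation, in which the bulky chlorosilane takes only the primary allylic C8 hydroxyl and the silyl triflate then caps the hindered C5 hydroxyl, gives three silyl ethers of graded lability (primary Et3Si, then secondary Et3Si, then t-BuPh2Si).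

Step 7
Reactants: 12 tris-silyl dienyl ether
Product: 13 (3E,4R)-3-{2-[(tert-butyldiphenylsilyl)oxy]ethylidene}-6-hydroxy-5,5-dimethyl-4-[(triethylsilyl)oxy]hexan-2-one
Conditions: PPTS (0.2 equiv), MeOH–H2O (10:1), 0 °C to rt
Reagents that add atoms: water, O
Why: Mild acid hydrolysis of the 2-ethoxydiene (enol ether hydrolysis) releases the C1 methyl ketone and the same acid cleaves the primary triethylsilyl ether at C3, while the hindered secondary C5 silyl ether and the tert-butyldiphenylsilyl ether should survive.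

Step 8
Reactants: 13 hydroxy enone
Product: 14 (3R,4E)-4-acetyl-6-[(tert-butyldiphenylsilyl)oxy]-2,2-dimethyl-3-[(triethylsilyl)oxy]hex-4-enal
Conditions: Dess–Martin periodinane, NaHCO3, CH2Cl2, 0 °C to rt
Reagents that add atoms: none
Why: Dess–Martin oxidation of the primary alcohol gives the C3 aldehyde, which has no α-hydrogen and can neither epimerise nor enolise.

Step 9
Reactants: 14 keto aldehyde
Product: 16 (2E,3R,5S)-2-{2-[(tert-butyldiphenylsilyl)oxy]ethylidene}-4,4-dimethyl-3-[(triethylsilyl)oxy]-5-[(trimethylsilyl)oxy]cyclohexan-1-one, via 2-silyloxydiene aldehyde 15 (not isolated)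
Conditions: i-Pr2NEt (1.6 equiv), Me3SiOTf (1.3 equiv), CH2Cl2 (0.01 M), −78 to −30 °C; aq. NaHCO3 work-up
Reagents that add atoms: trimethylsilyl trifluoromethanesulfonate, C[Si](C)(C)OS(=O)(=O)C(F)(F)F
Why: Soft enolisation by Me3SiOTf and i-Pr2NEt converts the C1 methyl ketone into the 2-silyloxydiene 15, whose terminal carbon C2 adds to the silyl-triflate-activated C3 aldehyde through an open transition state, and silyl transfer gives the β-silyloxy ketone; this is an intramolecular Mukaiyama aldol addition, closest to the known one-pot enol silane formation and Mukaiyama aldol of methyl ketones with non-enolisable aldehydes. Ring A closes in the 6-(enolendo)-exo-trig mode by forming C2–C3. The new stereocentre C3 is controlled by C5: allylic 1,3-strain against C8 holds the C5 silyloxy group axial in the chair-like transition state, and the aldehyde oxygen then points equatorially because the axial orientation would be 1,3-diaxial to that group, so the C3 oxygen should end trans to the C5 oxygen. The step needs site-selective enolisation and an untouched C6=C7 geometry: C4 is quaternary, C6 bears no hydrogen and C8 lies trans to the carbonyl out of reach of a cyclic deprotonation, so only C2 becomes nucleophilic. A hetero-Diels–Alder path is excluded because it would need a bridgehead double bond at C6, and high dilution suppresses intermolecular aldol addition.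

Step 10
Reactants: 16 ring A ketone
Product: 17 (1S,2Z,3R,5S)-2-{2-[(tert-butyldiphenylsilyl)oxy]ethylidene}-4,4-dimethyl-3-[(triethylsilyl)oxy]-5-[(trimethylsilyl)oxy]cyclohexan-1-ol
Conditions: i-Bu2AlH, CH2Cl2, −78 °C; aq. potassium sodium tartrate
Reagents that add atoms: none
Why: Carbonyl 1,2-reduction of the enone: allylic 1,3-strain against C8 keeps the C5 silyloxy group axial, where it blocks the syn face of C1, so hydride should be delivered to the opposite face and the C1 hydroxyl should form cis to the C5 oxygen and trans to the C3 oxygen.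

Step 11
Reactants: 17 allylic alcohol; 2 acetic anhydride
Product: 19 (1S,2Z,3R,5S)-2-{2-[(tert-butyldiphenylsilyl)oxy]ethylidene}-5-hydroxy-4,4-dimethyl-3-[(triethylsilyl)oxy]cyclohexyl acetate, via C1 acetate trimethylsilyl ether 18 (not isolated)
Conditions: Ac2O, pyridine, DMAP (cat.), CH2Cl2, 0 °C; then MeOH, PPTS, 0 °C
Reagents that add atoms: acetic anhydride (2), CC(=O)OC(C)=O
Why: Esterification of the only free hydroxyl (C1) followed by methanolysis of the labile trimethylsilyl ether frees the C3 hydroxyl without a regioselectivity problem and without touching the triethylsilyl ether, the tert-butyldiphenylsilyl ether or the acetate.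

Step 12
Reactants: 19 hydroxy acetate
Product: 21 (1S,2Z,3S,5R)-5-bromo-2-{2-[(tert-butyldiphenylsilyl)oxy]ethylidene}-4,4-dimethyl-3-[(triethylsilyl)oxy]cyclohexyl acetate, via C3 chloromethanesulfonate 20 (not isolated)
Conditions: ClCH2SO2Cl, pyridine, CH2Cl2, 0 °C; aqueous wash; then n-Bu4NBr, toluene, 60 °C
Reagents that add atoms: tetrabutylammonium bromide, CCCC[N+](CCCC)(CCCC)CCCC.[Br-]
Why: SN2 displacement of a chloromethanesulfonate by bromide with Walden inversion at C3: the sulfonate should react through the chair in which it is axial and the C1 acetate and C5 silyl ether are equatorial, so bromide attacks equatorially, the acetate cannot participate, and the non-polar solvent disfavours ionisation and methyl shift from C4.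

Step 13
Reactants: 21 C3 bromide
Product: 22 (1S,2E,3S,5R)-5-bromo-2-{2-[(tert-butyldiphenylsilyl)oxy]ethylidene}-3-hydroxy-4,4-dimethylcyclohexyl acetate
Conditions: HF·pyridine, pyridine, THF, 0 °C to rt
Reagents that add atoms: none
Why: Fluoride-mediated desilylation in which the secondary triethylsilyl ether is cleaved much faster than the primary tert-butyldiphenylsilyl ether, with acetate and bromide inert to buffered HF·pyridine.

Step 14
Reactants: 22 C5 allylic alcohol
Product: 23 (1S,2Z,3R,5R)-5-bromo-2-{2-[(tert-butyldiphenylsilyl)oxy]ethylidene}-3-chloro-4,4-dimethylcyclohexyl acetate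
Conditions: PPh3, (Cl3C)2CO, CH2Cl2, 0 °C to rt
Reagents that add atoms: hexachloroacetone, O=C(C(Cl)(Cl)Cl)C(Cl)(Cl)Cl
Why: Appel-type chlorination of an allylic alcohol (SN2 with inversion at C5): with the C1 acetate, C3 bromide and C5 oxygen all cis the ring should hold all three equatorial, so the C5 oxyphosphonium group lies in the plane of C6=C7 where ionisation and SN2′ attack at C7 lack orbital overlap, and chloride enters axially with relief of allylic 1,3-strain.

Step 15
Reactants: 23 C5 chloride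
Product: 24 (1S,2Z,3R,5R)-5-bromo-3-chloro-2-(2-hydroxyethylidene)-4,4-dimethylcyclohexyl acetate
Conditions: n-Bu4NF, AcOH (1:1), THF, 0 °C to rt
Reagents that add atoms: none
Why: Fluoride-mediated cleavage of the tert-butyldiphenylsilyl ether, buffered with acetic acid so that the C8 alkoxide is never free to displace the cis C5 chloride or to attack the acetate.

Step 16
Reactants: 24 primary allylic alcohol
Product: 25 (1S,2Z,3R,5R)-5-bromo-2-(2-bromoethylidene)-3-chloro-4,4-dimethylcyclohexyl acetate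
Conditions: CBr4, PPh3, CH2Cl2, 0 °C
Reagents that add atoms: tetrabromomethane, BrC(Br)(Br)Br
Why: Appel bromination of the primary allylic alcohol (SN2 at C8) under neutral conditions should complete the target, since the hindered secondary chloride and bromide and the acetate do not react with the phosphonium reagent.

Compound list
1 | (R)-pantolactone, (3R)-3-hydroxy-4,4-dimethyloxolan-2-one | CC1(C)COC(=O)[C@@H]1O | starting material
2 | acetic anhydride | CC(=O)OC(C)=O | starting material
3 | (3R)-4,4-dimethyl-2-oxooxolan-3-yl acetate | CC(=O)O[C@H]1C(=O)OCC1(C)C | intermediate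
4 | dilithium (2R)-2-(2-methyl-1-oxidopropan-2-yl)-5-oxo-2,5-dihydrofuran-3-olate | [Li+].[Li+].O=C1C=C([O-])[C@H](O1)C(C)(C)C[O-] | intermediate (not isolated)
5 | (5R)-4-[(triethylsilyl)oxy]-5-{2-methyl-1-[(triethylsilyl)oxy]propan-2-yl}furan-2(5H)-one | O=C1C=C(O[Si](CC)(CC)CC)[C@H](O1)C(C)(C)CO[Si](CC)(CC)CC | intermediate (not isolated)
6 | (5R)-4-hydroxy-5-{2-methyl-1-[(triethylsilyl)oxy]propan-2-yl}furan-2(5H)-one | O=C1C=C(O)[C@H](O1)C(C)(C)CO[Si](CC)(CC)CC | intermediate
7 | (2R)-2-{2-methyl-1-[(triethylsilyl)oxy]propan-2-yl}-5-oxo-2,5-dihydrofuran-3-yl trifluoromethanesulfonate | O=C1C=C(OS(=O)(=O)C(F)(F)F)[C@H](O1)C(C)(C)CO[Si](CC)(CC)CC | intermediate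
8 | tributyl(1-ethoxyethenyl)stannane | CCCC[Sn](CCCC)(CCCC)C(=C)OCC | starting material
9 | (5R)-4-(1-ethoxyethenyl)-5-{2-methyl-1-[(triethylsilyl)oxy]propan-2-yl}furan-2(5H)-one | O=C1C=C(C(=C)OCC)[C@H](O1)C(C)(C)CO[Si](CC)(CC)CC | intermediate
10 | (2E,4R)-3-(1-ethoxyethenyl)-5,5-dimethyl-6-[(triethylsilyl)oxy]hex-2-ene-1,4-diol | OC/C=C(/C(=C)OCC)[C@H](O)C(C)(C)CO[Si](CC)(CC)CC | intermediate
11 | (2E,4R)-1-[(tert-butyldiphenylsilyl)oxy]-3-(1-ethoxyethenyl)-5,5-dimethyl-6-[(triethylsilyl)oxy]hex-2-en-4-ol | CCOC(=C)/C(=C/CO[Si](c1ccccc1)(c1ccccc1)C(C)(C)C)[C@H](O)C(C)(C)CO[Si](CC)(CC)CC | intermediate (not isolated)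
12 | (2E,4R)-1-[(tert-butyldiphenylsilyl)oxy]-3-(1-ethoxyethenyl)-5,5-dimethyl-4,6-bis[(triethylsilyl)oxy]hex-2-ene | CCOC(=C)/C(=C/CO[Si](c1ccccc1)(c1ccccc1)C(C)(C)C)[C@H](O[Si](CC)(CC)CC)C(C)(C)CO[Si](CC)(CC)CC | intermediate
13 | (3E,4R)-3-{2-[(tert-butyldiphenylsilyl)oxy]ethylidene}-6-hydroxy-5,5-dimethyl-4-[(triethylsilyl)oxy]hexan-2-one | CC(=O)/C(=C/CO[Si](c1ccccc1)(c1ccccc1)C(C)(C)C)[C@H](O[Si](CC)(CC)CC)C(C)(C)CO | intermediate
14 | (3R,4E)-4-acetyl-6-[(tert-butyldiphenylsilyl)oxy]-2,2-dimethyl-3-[(triethylsilyl)oxy]hex-4-enal | CC(=O)/C(=C/CO[Si](c1ccccc1)(c1ccccc1)C(C)(C)C)[C@H](O[Si](CC)(CC)CC)C(C)(C)C=O | intermediate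
15 | (3S,4E)-6-[(tert-butyldiphenylsilyl)oxy]-2,2-dimethyl-3-[(triethylsilyl)oxy]-4-{1-[(trimethylsilyl)oxy]ethenyl}hex-4-enal | C=C(O[Si](C)(C)C)/C(=C/CO[Si](c1ccccc1)(c1ccccc1)C(C)(C)C)[C@H](O[Si](CC)(CC)CC)C(C)(C)C=O | intermediate (not isolated)
16 | (2E,3R,5S)-2-{2-[(tert-butyldiphenylsilyl)oxy]ethylidene}-4,4-dimethyl-3-[(triethylsilyl)oxy]-5-[(trimethylsilyl)oxy]cyclohexan-1-one | O=C1C[C@H](O[Si](C)(C)C)C(C)(C)[C@@H](O[Si](CC)(CC)CC)/C1=C\CO[Si](c1ccccc1)(c1ccccc1)C(C)(C)C | intermediate
17 | (1S,2Z,3R,5S)-2-{2-[(tert-butyldiphenylsilyl)oxy]ethylidene}-4,4-dimethyl-3-[(triethylsilyl)oxy]-5-[(trimethylsilyl)oxy]cyclohexan-1-ol | O[C@H]1C[C@H](O[Si](C)(C)C)C(C)(C)[C@@H](O[Si](CC)(CC)CC)/C1=C\CO[Si](c1ccccc1)(c1ccccc1)C(C)(C)C | intermediate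
18 | (1S,2Z,3R,5S)-2-{2-[(tert-butyldiphenylsilyl)oxy]ethylidene}-4,4-dimethyl-3-[(triethylsilyl)oxy]-5-[(trimethylsilyl)oxy]cyclohexyl acetate | CC(=O)O[C@H]1C[C@H](O[Si](C)(C)C)C(C)(C)[C@@H](O[Si](CC)(CC)CC)/C1=C\CO[Si](c1ccccc1)(c1ccccc1)C(C)(C)C | intermediate (not isolated)
19 | (1S,2Z,3R,5S)-2-{2-[(tert-butyldiphenylsilyl)oxy]ethylidene}-5-hydroxy-4,4-dimethyl-3-[(triethylsilyl)oxy]cyclohexyl acetate | CC(=O)O[C@H]1C[C@H](O)C(C)(C)[C@@H](O[Si](CC)(CC)CC)/C1=C\CO[Si](c1ccccc1)(c1ccccc1)C(C)(C)C | intermediate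
20 | (1S,2Z,3R,5S)-2-{2-[(tert-butyldiphenylsilyl)oxy]ethylidene}-5-{[(chloromethyl)sulfonyl]oxy}-4,4-dimethyl-3-[(triethylsilyl)oxy]cyclohexyl acetate | CC(=O)O[C@H]1C[C@H](OS(=O)(=O)CCl)C(C)(C)[C@@H](O[Si](CC)(CC)CC)/C1=C\CO[Si](c1ccccc1)(c1ccccc1)C(C)(C)C | intermediate (not isolated)
21 | (1S,2Z,3S,5R)-5-bromo-2-{2-[(tert-butyldiphenylsilyl)oxy]ethylidene}-4,4-dimethyl-3-[(triethylsilyl)oxy]cyclohexyl acetate | CC(=O)O[C@H]1C[C@@H](Br)C(C)(C)[C@@H](O[Si](CC)(CC)CC)/C1=C\CO[Si](c1ccccc1)(c1ccccc1)C(C)(C)C | intermediate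
22 | (1S,2E,3S,5R)-5-bromo-2-{2-[(tert-butyldiphenylsilyl)oxy]ethylidene}-3-hydroxy-4,4-dimethylcyclohexyl acetate | CC(=O)O[C@H]1C[C@@H](Br)C(C)(C)[C@@H](O)/C1=C\CO[Si](c1ccccc1)(c1ccccc1)C(C)(C)C | intermediate
23 | (1S,2Z,3R,5R)-5-bromo-2-{2-[(tert-butyldiphenylsilyl)oxy]ethylidene}-3-chloro-4,4-dimethylcyclohexyl acetate | CC(=O)O[C@H]1C[C@@H](Br)C(C)(C)[C@H](Cl)/C1=C\CO[Si](c1ccccc1)(c1ccccc1)C(C)(C)C | intermediate
24 | (1S,2Z,3R,5R)-5-bromo-3-chloro-2-(2-hydroxyethylidene)-4,4-dimethylcyclohexyl acetate | CC(=O)O[C@H]1C[C@@H](Br)C(C)(C)[C@H](Cl)/C1=C\CO | intermediate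
25 | (1S,2Z,3R,5R)-5-bromo-2-(2-bromoethylidene)-3-chloro-4,4-dimethylcyclohexyl acetate (CNP0362553.1) | CC(=O)O[C@H]1C[C@@H](Br)C(C)(C)[C@H](Cl)/C1=C\CBr | target

Total step count: 16. Longest linear sequence: 16 steps, from (R)-pantolactone 1 to 25.

Steps most likely to fail

1. Step 12 (bromide at C3). Substitution at the neopentyl C3 centre may be slower than elimination towards C2, methyl migration from C4 after ionisation may intervene, and the backside may be shielded by the C1 and C5 oxygens in the favoured chair. The fallback reverses the order of the two inversions; it sets out from 19 and comes back at 23. HF·pyridine would free the C5 hydroxyl to give (1S,2E,3R,5S)-2-{2-[(tert-butyldiphenylsilyl)oxy]ethylidene}-3,5-dihydroxy-4,4-dimethylcyclohexyl acetate F1. PPh3 and hexachloroacetone at 0 °C should then chlorinate only the allylic C5 hydroxyl with inversion, leaving the saturated neopentyl C3 hydroxyl, to give (1S,2Z,3S,5S)-2-{2-[(tert-butyldiphenylsilyl)oxy]ethylidene}-3-chloro-5-hydroxy-4,4-dimethylcyclohexyl acetate F2. With the C5 chlorine axial on the opposite face, the chair favoured by allylic strain carries the C3 oxygen axial and the C1 acetate equatorial. Chloromethanesulfonylation would give (1S,2Z,3S,5S)-2-{2-[(tert-butyldiphenylsilyl)oxy]ethylidene}-3-chloro-5-{[(chloromethyl)sulfonyl]oxy}-4,4-dimethylcyclohexyl acetate F3, and n-Bu4NBr in toluene should displace the sulfonate by equatorial attack to give 23.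

2. Step 14 (chloride at C5). The compressed equatorial C5 hydroxyl may be activated only slowly, and the oxyphosphonium ion pair may collapse with allylic transposition (chloride at C7) or without clean inversion. The fallback separates activation from substitution by using an isolated sulfonate in place of the phosphonium ion pair; it sets out from 22 and comes back at 23. ClCH2SO2Cl and pyridine would give (1S,2Z,3S,5R)-5-bromo-2-{2-[(tert-butyldiphenylsilyl)oxy]ethylidene}-3-{[(chloromethyl)sulfonyl]oxy}-4,4-dimethylcyclohexyl acetate F4, which is purified and then treated with LiCl in DMF at rt, so that chloride attacks the in-plane sulfonate axially.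

3. Step 2 (Lacey–Dieckmann ring transfer). Deprotonation at C5 instead of the acetate methyl (epimerisation or acyl shift to carbon) or intermolecular Claisen condensation may compete with ring closure. The fallback builds the same tetronic acid stepwise from ring-opened pantoate; it sets out from 1 and comes back at 6. Saponification with NaOH and acetalisation with 4-methoxybenzaldehyde dimethyl acetal and camphorsulfonic acid would give (2R,4R)-2-(4-methoxyphenyl)-5,5-dimethyl-1,3-dioxane-4-carboxylic acid F5. Masamune chain extension (carbonyldiimidazole, then Mg(O2CCH2CO2Et)2) would give ethyl 3-[(2R,4R)-2-(4-methoxyphenyl)-5,5-dimethyl-1,3-dioxan-4-yl]-3-oxopropanoate F6. Aqueous HCl in THF at 40 °C should cleave the acetal and let the C5 hydroxyl lactonise onto the ester to give (5R)-4-hydroxy-5-(1-hydroxy-2-methylpropan-2-yl)furan-2(5H)-one F7. Silylation with Et3SiCl and imidazole would give 5, and aqueous work-up returns to 6.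

Further compounds
F1 | step 12 | (1S,2E,3R,5S)-2-{2-[(tert-butyldiphenylsilyl)oxy]ethylidene}-3,5-dihydroxy-4,4-dimethylcyclohexyl acetate | CC(=O)O[C@H]1C[C@H](O)C(C)(C)[C@@H](O)/C1=C\CO[Si](c1ccccc1)(c1ccccc1)C(C)(C)C
F2 | step 12 | (1S,2Z,3S,5S)-2-{2-[(tert-butyldiphenylsilyl)oxy]ethylidene}-3-chloro-5-hydroxy-4,4-dimethylcyclohexyl acetate | CC(=O)O[C@H]1C[C@H](O)C(C)(C)[C@H](Cl)/C1=C\CO[Si](c1ccccc1)(c1ccccc1)C(C)(C)C
F3 | step 12 | (1S,2Z,3S,5S)-2-{2-[(tert-butyldiphenylsilyl)oxy]ethylidene}-3-chloro-5-{[(chloromethyl)sulfonyl]oxy}-4,4-dimethylcyclohexyl acetate | CC(=O)O[C@H]1C[C@H](OS(=O)(=O)CCl)C(C)(C)[C@H](Cl)/C1=C\CO[Si](c1ccccc1)(c1ccccc1)C(C)(C)C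
F4 | step 14 | (1S,2Z,3S,5R)-5-bromo-2-{2-[(tert-butyldiphenylsilyl)oxy]ethylidene}-3-{[(chloromethyl)sulfonyl]oxy}-4,4-dimethylcyclohexyl acetate | CC(=O)O[C@H]1C[C@@H](Br)C(C)(C)[C@@H](OS(=O)(=O)CCl)/C1=C\CO[Si](c1ccccc1)(c1ccccc1)C(C)(C)C
F5 | step 2 | (2R,4R)-2-(4-methoxyphenyl)-5,5-dimethyl-1,3-dioxane-4-carboxylic acid | OC(=O)[C@@H]1O[C@H](c2ccc(OC)cc2)OCC1(C)C
F6 | step 2 | ethyl 3-[(2R,4R)-2-(4-methoxyphenyl)-5,5-dimethyl-1,3-dioxan-4-yl]-3-oxopropanoate | CCOC(=O)CC(=O)[C@@H]1O[C@H](c2ccc(OC)cc2)OCC1(C)C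
F7 | step 2 | (5R)-4-hydroxy-5-(1-hydroxy-2-methylpropan-2-yl)furan-2(5H)-one | O=C1C=C(O)[C@H](O1)C(C)(C)CO
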